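# Proposed total synthesis of the target by [2,3]-Wittig contraction of a thirteen-membered allylic ether

## Analysis of the target

The target (44) is a germacranolide. Its ten-membered carbocycle C1–C10 holds a C1=C10 double bond that is cis within the ring (C2 and C9 on the same side) and carries the C14 carboxyl. An α-methylene γ-lactone (O6–C12, C11=C13) is trans-fused at C6/C7.

All eight sp3 ring carbons C2–C9 are stereogenic and contiguous (2R,3R,4R,5R,6S,7R,8S,9S). Both epoxides (C2–C3, and C4–C5 with the methyl on C4) have their ring carbons cis. O5 and O6 are syn, and the two acyloxy groups on C8 and C9 are syn. C8 carries a (2R,3R)-epoxyangelate and C9 an acetate.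

The sensitive groups are:
- the vinyl epoxide C1=C10–C2(O), conjugated with the acid;
- the trisubstituted epoxide next to the lactone oxygen (opened by acid, prone to Payne migration in base);
- the Michael-accepting methylene lactone;
- two different esters on neighbouring carbinols, which can migrate.

The difficulty is to close a ten-membered ring carrying eight contiguous stereocentres and to tell O8 from O9.

The route rests on the unit C8(OH)–C7–C11(=C13)–C12. A homoallylic alcohol of this kind is the retron of a [2,3]-Wittig shift. Replacing the C7–C8 bond by an O8–C13 bond opens the carbocycle into a thirteen-membered allylic ether with a C9 ketone, so the ring-forming step also leaves O8 and O9 at different oxidation levels.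

## Retrosynthetic reasoning

**C14 oxidation level (44 ⇒ 43 ⇒ 42 ⇒ 41).** The free acid would not survive the amide base, hydride and acylation steps. C14 is therefore carried as a p-methoxybenzyl-protected allylic alcohol and raised to the acid in the last three steps. Nothing skeletal is cut here.

**Lactone and the two esters (41 ⇒ 39 ⇒ 38 ⇒ 37 ⇒ 31 + 35).** The lactone C12–O6 bond is cut to the silyl-protected hydroxy ester 39. The acetate comes from the C9 alcohol 38, and 38 from the C9 ketone 37 by hydride addition. The epoxyangelate C–O bond is cut to the α-ketol 31 and the acid 35. The order matters for two reasons: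
- O8 is acylated while C9 is still a ketone, which is the only point where the two oxygens differ.
- O8 must be blocked before O6 is freed, because both are γ to the C12 ester and either could lactonize.

**Key disconnection (31 ⇒ 29).** The C7–C8 bond is cut and O8 is reconnected to C13, moving the double bond from C11=C13 to C7=C11. This is chosen over cutting any other ring bond because:
- the thirteen-membered ether 29 is unstrained and easy to close;
- C8 is the only enolizable position of 29;
- the forward shift delivers C7 with its three-carbon acrylate unit and the C8 oxygen in one operation.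

The forward reaction has to form C7–C8 across the macrocycle from the enolate 30 and set 7R and 8S.

**C9–C10 bond of the macrocycle (29 ⇒ 28 ⇒ 27).** The enone is taken back to the allylic alcohol 28, whose C9–C10 bond is cut to an alkenyl iodide and an aldehyde in 27 (nickel/chromium-mediated closure). An olefination closure at C7=C11 with the C9 ketone already present was rejected: a phosphonate carbanion at C11 lies five atoms from C9 and would close a dihydrofuran by intramolecular olefination of the ketone. The C9 carbonyl is therefore created only after the ring exists.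

**C7=C11 bond (27 ⇒ 26 ⇒ 22 + 25; 25 ⇒ 23 + 24).** The (E)-enoate is cut by a phosphonate olefination into aldehyde 22 and phosphonate 25, which already contains C11, C12, C13, the ether oxygen, C8 and C9. Reagent 25 is the oxa-Michael adduct of diol 23 and vinylphosphonate 24. The forward reaction has to place C6 cis to C13.

**C1=C10 bond (22 ⇒ 21 ⇒ 20 ⇒ 19 ⇒ 16 + 17).** The trisubstituted iodoalkene is cut at C1=C10 into epoxy aldehyde 16 and the ylide 17, used as its α-iodo derivative 18. A stabilized α-iodo ylide puts the aldehyde residue cis to iodine. After the later C–C coupling with retention, C2 therefore ends cis to C9, as the ring requires.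

**C2–C3 epoxide (16 ⇒ 15 ⇒ 14 ⇒ 11 + 12).** The cis epoxide is opened to a syn chlorohydrin, and the C2–C3 bond is cut to aldehyde 11 and a chloroallyl unit from 12. A reagent-controlled allylboration is preferred to epoxidizing a Z-alkene, because no hydroxyl is available to direct a peracid to one face next to the quaternary C4. The extra vinyl carbon is removed by ozonolysis.

**C4–C5 epoxide (11 ⇒ 10 ⇒ 9 ⇒ 8 ⇒ 7).** The epoxide is removed to the (Z)-allylic alcohol 7. In the forward direction the free C6 hydroxyl directs the peracid, and A1,3 strain from the Z substituent makes this threo-selective. C4 and C5 thus follow from C6.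

**Z-trisubstituted alkene and C6 (7 ⇒ 6 ⇒ 5 ⇒ 4 ⇒ 2 + 3; 2 ⇒ 1).** The C4=C5 bond is cut by a Z-selective phosphonate olefination into the glyceraldehyde acetonide 2 and phosphonate 3. C6 comes from the chiral pool, as alcohol 1.

**Side chain (35 ⇒ 34 ⇒ 33 ⇒ 32).** The acid is taken back to the epoxy alcohol 34, made by asymmetric epoxidation of the (Z)-allylic alcohol 33 from angelic acid 32.

## Alternatives that were turned down

**Alternative 1: Eschenmoser–Tanabe fragmentation of a decalin epoxy ketone.**
- Disconnection: a C3–C8 bond is added, so the ten-membered ring becomes a decalin.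
- Forward key step: the tosylhydrazone of a C2 ketone next to a C3–C8 ring-fusion epoxide loses nitrogen and sulfinate. C3–C8 breaks and A1 results, a ten-membered C8 ketone with a C2≡C3 alkyne.
- For it: the medium ring comes from a six-six bicycle with no dilution requirement, and the cis C1=C10 geometry is fixed in a cyclohexene. On reliability of ring formation it is stronger than the chosen route.
- Against it: A1 lacks the C2 and C3 oxygen centres. The alkyne must be semi-reduced in the ring and the resulting cis alkene epoxidized on one face under transannular control only. The C8 ketone makes C7 epimerizable, C8 and C9 must still be told apart after reduction, and the C13 methylene has to be added next to that ketone. The acid-labile C4–C5 epoxide must also survive hydrazone formation.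
- Comparison: the chosen route sets C2–C6 in open-chain intermediates under reagent or hydroxyl control and forms C7 and C8 in the ring-forming step. From A1 about nine further steps with two uncontrolled stereocentres remain, against seven from 31.

**Alternative 2: nickel/chromium closure of the ten-membered ring at C9–C10.**
- Disconnection: C9–C10.
- Forward key step: CrCl2 with catalytic NiCl2 turns a C10 alkenyl iodide (an α-iodoenoate) into an alkenylchromium species that adds to a C9 aldehyde. This gives A2, the C9 alcohol of the target as its 2-(trimethylsilyl)ethyl ester.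
- For it: it is the most convergent plan. A2 is two steps from 44, so on step economy after the key step it is clearly stronger. The metal pair tolerates epoxides and esters.
- Against it:
  - Direct closure of a ten-membered ring is the hardest ring size, with transannular strain and a dilution requirement.
  - An alkenylchromium α to an ester is allenoate-like, so it adds slowly and can lose geometry.
  - The aldehyde sits next to C8 bearing the epoxyangelate, so it can epimerize or eliminate.
  - C9 is created in the closure without an obvious control element.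
  - The methylene lactone is exposed to low-valent metals.
- Comparison: the chosen route uses the same coupling (step 20), but for an unstrained thirteen-membered ring and at an aldehyde without an α-stereocentre, and the carbinol centre is then erased by oxidation. The ten-membered ring is closed by an intramolecular shift that does not depend on dilution. The price is about five more steps after ring formation.

**Alternative 3: anionic oxy-Cope expansion of a diepoxycyclohexanol.**
- Disconnection: C8–C9 is cut and C1–C6 is added, giving a cis-1,2-dialkenyl cyclohexanol.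
- Forward key step: the potassium alkoxide undergoes a [3,3] shift to A3, the ten-membered C6 ketone with both epoxides, 8-O-PMB and 9-O-silyl groups.
- For it: ring expansion needs no dilution. Both epoxides are set on a rigid cyclohexane, and O8 and O9 arrive already differentiated. On these points it is as strong as or stronger than the chosen route.
- Against it:
  - A3 has a bare C7 methylene and a C6 ketone. The whole C11–C13 unit must be attached at C7 through an enolate that has the C8 ether as a β-leaving group.
  - C6 must then be reduced to 6S and C7 set.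
  - The alkoxide sits on a carbon next to the C4–C5 epoxide, so epoxide migration competes with the shift.
  - Both joining alkene termini are oxygen-substituted, so C8/C9 depend on two enol-ether geometries.
- Comparison: in the chosen route C6 is fixed before the key step, and the key step itself installs the C7 side chain and O8. Alternative 3 leaves more bonds and more stereochemical risk after the ring is formed.

Key step: step 22

## Route

Remark: locants in names are germacrane locants of the target (C1–C14), also for open-chain intermediates. Compound 28 is carried as a mixture of C9 epimers because C9 becomes a ketone in step 21.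

Step 1
Reactants: 1 (R)-(2,2-dimethyl-1,3-dioxolan-4-yl)methanol
Product: 2 (S)-2,2-dimethyl-1,3-dioxolane-4-carbaldehyde
Conditions: (COCl)2, DMSO, CH2Cl2, −78 °C; Et3N; used crude
Reagents that add atoms: none
Why: Swern oxidation of a primary alcohol; at −78 °C the α-alkoxy centre should not epimerize, and the labile aldehyde is used at once.

Step 2
Reactants: 2 (S)-2,2-dimethyl-1,3-dioxolane-4-carbaldehyde; 3 ethyl 2-[bis(2,2,2-trifluoroethoxy)phosphoryl]propanoate
Product: 4 ethyl (2Z)-3-[(4R)-2,2-dimethyl-1,3-dioxolan-4-yl]-2-methylprop-2-enoate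
Conditions: KN(SiMe3)2, 18-crown-6, THF, −78 °C
Reagents that add atoms: none
Why: Still–Gennari olefination; the electron-poor phosphonate eliminates from the kinetic adduct and should give the (Z)-trisubstituted enoate (ester cis to the dioxolane), which fixes the later cis relation of C3 and C6 on the C4–C5 epoxide.

Step 3
Reactants: 4 ethyl (2Z)-3-[(4R)-2,2-dimethyl-1,3-dioxolan-4-yl]-2-methylprop-2-enoate
Product: 5 (2Z)-3-[(4R)-2,2-dimethyl-1,3-dioxolan-4-yl]-2-methylprop-2-en-1-ol
Conditions: iBu2AlH, CH2Cl2, −78 °C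
Reagents that add atoms: none
Why: 1,2-reduction of an enoate to the allylic alcohol by an aluminium hydride; the alkene geometry is retained.

Step 4
Reactants: 5 (2Z)-3-[(4R)-2,2-dimethyl-1,3-dioxolan-4-yl]-2-methylprop-2-en-1-ol
Product: 6 (4R)-4-[(1Z)-3-(4-methoxybenzyloxy)-2-methylprop-1-enyl]-2,2-dimethyl-1,3-dioxolane
Conditions: NaH, 4-methoxybenzyl chloride, Bu4NI (cat.), THF/DMF, 0 °C to rt
Reagents that add atoms: 4-methoxybenzyl chloride, COc1ccc(CCl)cc1
Why: Williamson etherification; masking O3 lets the acetonide be removed and the C6 hydroxyl act alone as director.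

Step 5
Reactants: 6 (4R)-4-[(1Z)-3-(4-methoxybenzyloxy)-2-methylprop-1-enyl]-2,2-dimethyl-1,3-dioxolane
Product: 7 (2R,3Z)-5-(4-methoxybenzyloxy)-4-methylpent-3-ene-1,2-diol
Conditions: AcOH/H2O 4:1, 40 °C
Reagents that add atoms: none
Why: acid-catalysed acetal hydrolysis; dilute acetic acid should leave the allylic p-methoxybenzyl ether and the Z alkene untouched.

Step 6
Reactants: 7 (2R,3Z)-5-(4-methoxybenzyloxy)-4-methylpent-3-ene-1,2-diol
Product: 8 (1S)-1-[(2R,3S)-3-(4-methoxybenzyloxymethyl)-3-methyloxiran-2-yl]ethane-1,2-diol (threo epoxy diol; 4S,5R,6S)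
Conditions: mCPBA, NaHCO3, CH2Cl2, 0 °C
Reagents that add atoms: 3-chloroperbenzoic acid, OOC(=O)c1cccc(Cl)c1
Why: hydroxyl-directed (Henbest) epoxidation; A1,3 strain with the Z substituent on C4 holds H6 in the alkene plane, so the peracid bound to O6 should attack the face syn to the hydroxyl and give the threo epoxy alcohol, setting C4 and C5 from C6.

Step 7
Reactants: 8 (1S)-1-[(2R,3S)-3-(4-methoxybenzyloxymethyl)-3-methyloxiran-2-yl]ethane-1,2-diol
Product: 9 (2R,3S)-2-[(1S)-1,2-bis(triethylsilyloxy)ethyl]-3-(4-methoxybenzyloxymethyl)-3-methyloxirane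
Conditions: Et3SiCl, imidazole, DMAP (cat.), DMF, 0 °C to rt
Reagents that add atoms: chlorotriethylsilane, CC[Si](Cl)(CC)CC
Why: silylation of both hydroxyls; the primary ether is the latent C7 aldehyde and the secondary one protects O6 up to step 29.

Step 8
Reactants: 9 (2R,3S)-2-[(1S)-1,2-bis(triethylsilyloxy)ethyl]-3-(4-methoxybenzyloxymethyl)-3-methyloxirane
Product: 10 {(2S,3R)-3-[(1S)-1,2-bis(triethylsilyloxy)ethyl]-2-methyloxiran-2-yl}methanol
Conditions: DDQ, CH2Cl2/pH 7 buffer, 0 °C
Reagents that add atoms: none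
Why: oxidative cleavage of a p-methoxybenzyl ether (benzylic hydride abstraction, then hydrolysis); buffering should keep the silyl ethers and the epoxide intact.

Step 9
Reactants: 10 {(2S,3R)-3-[(1S)-1,2-bis(triethylsilyloxy)ethyl]-2-methyloxiran-2-yl}methanol
Product: 11 (2R,3R)-3-[(1S)-1,2-bis(triethylsilyloxy)ethyl]-2-methyloxirane-2-carbaldehyde
Conditions: Dess–Martin periodinane, NaHCO3, CH2Cl2, rt
Reagents that add atoms: none
Why: Dess–Martin oxidation; the aldehyde has no α-hydrogen and cannot epimerize.

Step 10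
Reactants: 11 (2R,3R)-3-[(1S)-1,2-bis(triethylsilyloxy)ethyl]-2-methyloxirane-2-carbaldehyde; 12 3-chloroprop-1-ene
Product: 14 (1S,2S)-1-{(2S,3R)-3-[(1S)-1,2-bis(triethylsilyloxy)ethyl]-2-methyloxiran-2-yl}-2-chlorobut-3-en-1-ol (syn chlorohydrin), via chloroallylborane 13 (not isolated)
Conditions: 12, (+)-B-methoxydiisopinocampheylborane, LiN(c-C6H11)2, THF, −95 °C; BF3·OEt2; then 11, −95 °C; NaBO3·4H2O, THF/H2O
Reagents that add atoms: none
Why: Oehlschlager–Brown (Z)-γ-chloroallylboration; the chair transition state of the Z-allylborane gives the syn chlorohydrin, and the isopinocampheyl groups derived from (−)-α-pinene should direct the reagent to the Re face of the aldehyde, setting C3 and C2 under reagent control.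

Step 11
Reactants: 14 syn chlorohydrin
Product: 15 (2R,3R)-2-[(1S)-1,2-bis(triethylsilyloxy)ethyl]-3-[(2R,3R)-3-ethenyloxiran-2-yl]-3-methyloxirane (cis vinyl epoxide)
Conditions: DBU, CH2Cl2, 0 °C to rt
Reagents that add atoms: none
Why: intramolecular Williamson displacement (3-exo-tet) of the allylic chloride by the C3 alkoxide with inversion at C2, so the syn chlorohydrin gives the cis 2,3-epoxide; closure onto the activated chloride should outrun Payne migration.

Step 12
Reactants: 15 cis vinyl epoxide
Product: 16 (2S,3R)-3-{(2R,3R)-3-[(1S)-1,2-bis(triethylsilyloxy)ethyl]-2-methyloxiran-2-yl}oxirane-2-carbaldehyde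
Conditions: O3, CH2Cl2, −78 °C; PPh3; used crude
Reagents that add atoms: ozone, [O-][O+]=O
Why: ozonolysis of the only alkene with reductive work-up; the cis epoxy aldehyde is taken on at once to avoid epimerization at C2.

Step 13
Reactants: 16 cis epoxy aldehyde; 17 methyl (triphenylphosphoranylidene)acetate
Product: 19 methyl (2Z)-2-iodo-3-[(2R,3R)-epoxide]prop-2-enoate (C1=C10 iodoenoate: 10-iodo, C14 methyl ester, 2R,3R,4R,5R,6S), via iodo ylide 18 (not isolated)
Conditions: 17, N-iodosuccinimide, K2CO3, CH2Cl2, −20 °C to 0 °C; then 16, rt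
Reagents that add atoms: N-iodosuccinimide, O=C1CCC(=O)N1I
Why: Wittig olefination with an α-iodo ester-stabilized ylide; as for other stabilized ylides the aldehyde residue should end trans to the ester, hence cis to iodine, which places C2 cis to the position later taken by C9.

Step 14
Reactants: 19 (Z)-iodoenoate
Product: 20 (2Z)-2-iodoprop-2-en-1-ol (C14 alcohol of 19; 2R,3R,4R,5R,6S)
Conditions: iBu2AlH, CH2Cl2, −78 °C
Reagents that add atoms: none
Why: 1,2-reduction of the enoate; at −78 °C the ester should react before the alkenyl iodide or the vinyl epoxide.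

Step 15
Reactants: 20 (Z)-iodo allylic alcohol
Product: 21 open-chain C1–C7 iodide (1Z; 10-iodo; 14-O-p-methoxybenzyl; 2,3- and 4,5-epoxides; 6,7-bis-O-triethylsilyl; 2R,3R,4R,5R,6S)
Conditions: NaH, 4-methoxybenzyl chloride, Bu4NI (cat.), DMF, 0 °C
Reagents that add atoms: 4-methoxybenzyl chloride, COc1ccc(CCl)cc1
Why: Williamson etherification; C14 is trans to C2 on the alkene, so the alkoxide cannot reach the vinyl epoxide.

Step 16
Reactants: 21 open-chain C1–C7 iodide
Product: 22 C7 aldehyde (6-O-triethylsilyl; 2R,3R,4R,5R,6R by CIP, same spatial arrangement)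
Conditions: (COCl)2, DMSO, CH2Cl2, −78 to −40 °C; Et3N, −78 °C to rt
Reagents that add atoms: none
Why: Swern oxidation applied to the bis-silyl ether; the chlorosulfonium reagent cleaves the unhindered primary triethylsilyl ether and oxidizes it directly to the aldehyde, while the secondary silyl ether is expected to stay.

Step 17
Reactants: 23 ethane-1,2-diol; 24 methyl 2-(dimethoxyphosphoryl)prop-2-enoate
Product: 25 methyl 2-(dimethoxyphosphoryl)-3-(2-hydroxyethoxy)propanoate
Conditions: 23 (5 equiv), K2CO3 (cat.), THF, 0 °C to rt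
Reagents that add atoms: none
Why: base-catalysed oxa-Michael addition of a primary alcohol to a vinylphosphonate; excess diol suppresses double addition.

Step 18
Reactants: 22 C7 aldehyde; 25 methyl 2-(dimethoxyphosphoryl)-3-(2-hydroxyethoxy)propanoate
Product: 26 (7E)-enoate (C11 bears CO2Me and C13H2–O–CH2CH2OH; 6-O-triethylsilyl; diepoxide; 1Z-10-iodo-14-O-p-methoxybenzyl; 2R,3R,4R,5R,6S)
Conditions: LiCl, iPr2NEt, MeCN, 0 °C to rt
Reagents that add atoms: none
Why: Horner–Wadsworth–Emmons reaction under Masamune–Roush conditions; an α-substituted phosphonoacetate and an α-branched aldehyde should give the (E)-enoate (C6 trans to the ester, cis to C13), and the mild base spares the α-silyloxy centre.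

Step 19
Reactants: 26 (7E)-enoate with primary alcohol
Product: 27 C9 aldehyde (C13H2–O–C8H2–C9HO; otherwise as 26)
Conditions: Dess–Martin periodinane, NaHCO3, CH2Cl2, 0 °C; used crude
Reagents that add atoms: none
Why: Dess–Martin oxidation of the only free hydroxyl; neutral conditions suit the α-alkoxy aldehyde.

Step 20
Reactants: 27 C9 aldehyde
Product: 28 thirteen-membered allylic alcohol (ring C9–C8–O–C13–C11–C7–C6–C5–C4–C3–C2–C1–C10; 1(10)Z, 7(11)E; 2R,3R,4R,5R,6S; C9 epimers)
Conditions: CrCl2 (10 equiv), NiCl2 (cat.), DMSO/THF, rt, 0.003 M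
Reagents that add atoms: none
Why: Nozaki–Hiyama–Kishi reaction; zerovalent nickel inserts into the C10–I bond, the alkenyl group passes to trivalent chromium with retention and adds to the aldehyde, closing an unstrained thirteen-membered ring (13-exo-trig) at high dilution; the C9 centre is not controlled and need not be.

Step 21
Reactants: 28 thirteen-membered allylic alcohol
Product: 29 thirteen-membered keto allylic ether (C9 ketone; 1(10)Z, 7(11)E; 2R,3R,4R,5R,6S)
Conditions: Dess–Martin periodinane, NaHCO3, CH2Cl2, rt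
Reagents that add atoms: none
Why: Dess–Martin oxidation of an allylic alcohol to the enone; both C9 epimers converge.

Step 22
Reactants: 29 thirteen-membered keto allylic ether
Product: 31 ten-membered C8-hydroxy C9-ketone with the C7 α-methylene ester chain (2R,3R,4R,5R,6S,7R,8S), via lithium enolate 30 (not isolated)
Conditions: LiN(SiMe3)2, THF, −78 °C; AcOH quench at −78 °C
Reagents that add atoms: none
Why: LiN(SiMe3)2 removes a C8 proton, the only enolizable position and one activated by both the carbonyl and the ether oxygen, to give enolate 30. The enolate undergoes a suprafacial [2,3]-sigmatropic (Wittig) shift through a five-membered envelope of C8, O, C13, C11 and C7: C7–C8 forms, O–C13 breaks and the double bond moves to C11=C13, leaving the C8 alkoxide. The closest known types are the enolate [2,3]-Wittig rearrangement of α-allyloxy ketones and the [2,3]-Wittig contraction of thirteen-membered allylic ethers to cyclodecenols; because the acceptor is an enoate, conjugate addition with β-alkoxide loss would lead to the same product. The ten-membered ring closes transannularly by 13-to-10 contraction; read as a conjugate addition this would be 5-endo-trig, so the concerted shift is the expected path. C7 is controlled by C6: A1,3 strain with C13H2 holds H6 in the enoate plane, the ring chain ties C5 and the attacking C8 to the same face, and the silyloxy group lies anti to the forming bond, which should give 7R. C8 is controlled by the envelope: with the C9 carbonyl exo (a cis-fused five/ten transition state), an allylic ether whose terminal substituent C6 is cis to C13H2 gives the syn arrangement of O8 and C6, which is 8S. The step needs the [2,3] shift to win over a [1,2] shift and over γ-deprotonation at C2; low temperature, the lithium counter-ion and the lack of any other α-hydrogen should secure this. The cold quench keeps the C8 alkoxide from attacking the C12 ester.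

Step 23
Reactants: 32 (2Z)-2-methylbut-2-enoic acid (angelic acid)
Product: 33 (2Z)-2-methylbut-2-en-1-ol
Conditions: LiAlH4, Et2O, 0 °C
Reagents that add atoms: none
Why: hydride reduction of an α,β-unsaturated acid to the allylic alcohol; at 0 °C the Z geometry should be kept.

Step 24
Reactants: 33 (2Z)-2-methylbut-2-en-1-ol
Product: 34 [(2S,3R)-2,3-dimethyloxiran-2-yl]methanol
Conditions: Ti(OiPr)4 (cat.), L-(+)-diethyl tartrate (cat.), t-BuOOH, 4 Å sieves, CH2Cl2, −20 °C
Reagents that add atoms: tert-butyl hydroperoxide, CC(C)(C)OO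
Why: Katsuki–Sharpless asymmetric epoxidation; with the L-(+)-tartrate a (Z)-allylic alcohol should give the (2S,3R) epoxy alcohol, the same facial sense as for other Z-allylic alcohols.

Step 25
Reactants: 34 [(2S,3R)-2,3-dimethyloxiran-2-yl]methanol
Product: 35 (2R,3R)-2,3-dimethyloxirane-2-carboxylic acid (epoxyangelic acid)
Conditions: TEMPO (cat.), PhI(OAc)2, MeCN/H2O, rt
Reagents that add atoms: water, O
Why: oxoammonium oxidation of the primary alcohol through the aldehyde hydrate to the acid; the α-carbon is quaternary, so no centre can epimerize (the descriptor at C2 changes by CIP only).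

Step 26
Reactants: 31 ten-membered C8-hydroxy C9-ketone; 35 (2R,3R)-2,3-dimethyloxirane-2-carboxylic acid
Product: 37 C8 (2R,3R)-epoxyangelate of 31 (C9 ketone), via mixed anhydride 36 (not isolated)
Conditions: 35, 2,4,6-trichlorobenzoyl chloride, Et3N, THF, rt; then 31, DMAP, toluene, rt
Reagents that add atoms: none
Why: Yamaguchi esterification; DMAP should attack the aliphatic carbonyl of the mixed anhydride, and acylating O8 while C9 is a ketone differentiates the two oxygens and blocks O8 before O6 is freed.

Step 27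
Reactants: 37 C8 epoxyangelate C9 ketone
Product: 38 (9S)-alcohol (2R,3R,4R,5R,6S,7R,8S,9S)
Conditions: NaBH4, CeCl3·7H2O, MeOH, −78 °C
Reagents that add atoms: none
Why: Luche reduction (1,2-selective for the enone and faster than conjugate reduction of the acrylate); Felkin–Anh addition anti to the C8 acyloxy group gives the syn 8,9-relationship, which is 9S, provided the ring does not override it.

Step 28
Reactants: 38 (9S)-alcohol
Product: 39 C9 acetate (C8 epoxyangelate, 6-O-triethylsilyl, C12 methyl ester, 14-O-p-methoxybenzyl)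
Conditions: Ac2O, DMAP (cat.), pyridine, CH2Cl2, 0 °C to rt
Reagents that add atoms: acetic anhydride, CC(=O)OC(C)=O
Why: DMAP-catalysed acetylation of the allylic secondary alcohol; the hindered epoxyangelate should not migrate under these conditions.

Step 29
Reactants: 39 C9 acetate
Product: 41 6,12-lactone (α-methylene γ-lactone, trans-fused; 14-O-p-methoxybenzyl), via hydroxy ester 40 (not isolated)
Conditions: HF·pyridine, pyridine, THF, 0 °C to rt; then PPTS (cat.), CH2Cl2, rt
Reagents that add atoms: none
Why: fluoride desilylation, then lactonization (5-exo-trig acyl substitution of O6 on the C12 methyl ester); O8 and O9 are already acylated, so only the 6,12-lactone can form.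

Step 30
Reactants: 41 6,12-lactone
Product: 42 C14 allylic alcohol
Conditions: DDQ, CH2Cl2/pH 7 buffer, 0 °C to rt
Reagents that add atoms: none
Why: oxidative cleavage of the allylic p-methoxybenzyl ether under neutral conditions that should spare the epoxides, the esters and the methylene lactone.

Step 31
Reactants: 42 C14 allylic alcohol
Product: 43 C14 enal
Conditions: Dess–Martin periodinane, NaHCO3, CH2Cl2, rt
Reagents that add atoms: none
Why: Dess–Martin oxidation of the allylic alcohol; buffered neutral conditions suit the vinyl epoxide.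

Step 32
Reactants: 43 C14 enal
Product: 44 target
Conditions: NaClO2, NaH2PO4, 2-methylbut-2-ene, t-BuOH/H2O, 0 °C to rt
Reagents that add atoms: sodium chlorite, [Na+].[O-]Cl=O
Why: Pinnick oxidation of the enal to the acid; the alkene scavenger removes hypochlorous acid before it can reach the methylene lactone or the epoxides.

## Compound list

1 | (R)-(2,2-dimethyl-1,3-dioxolan-4-yl)methanol | OC[C@@H]1COC(C)(C)O1 | starting material
2 | (S)-2,2-dimethyl-1,3-dioxolane-4-carbaldehyde | O=C[C@@H]1COC(C)(C)O1 | intermediate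
3 | ethyl 2-[bis(2,2,2-trifluoroethoxy)phosphoryl]propanoate | CCOC(=O)C(C)P(=O)(OCC(F)(F)F)OCC(F)(F)F | starting material
4 | ethyl (2Z)-3-[(4R)-2,2-dimethyl-1,3-dioxolan-4-yl]-2-methylprop-2-enoate | CCOC(=O)/C(C)=C\[C@@H]1COC(C)(C)O1 | intermediate
5 | (2Z)-3-[(4R)-2,2-dimethyl-1,3-dioxolan-4-yl]-2-methylprop-2-en-1-ol | OC/C(C)=C\[C@@H]1COC(C)(C)O1 | intermediate
6 | (4R)-4-[(1Z)-3-(4-methoxybenzyloxy)-2-methylprop-1-enyl]-2,2-dimethyl-1,3-dioxolane | COc1ccc(COC/C(C)=C\[C@@H]2COC(C)(C)O2)cc1 | intermediate
7 | (2R,3Z)-5-(4-methoxybenzyloxy)-4-methylpent-3-ene-1,2-diol | COc1ccc(COC/C(C)=C\[C@@H](O)CO)cc1 | intermediate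
8 | (1S)-1-[(2R,3S)-3-(4-methoxybenzyloxymethyl)-3-methyloxiran-2-yl]ethane-1,2-diol | OC[C@H](O)[C@H]1O[C@@]1(C)COCc1ccc(OC)cc1 | intermediate
9 | (2R,3S)-2-[(1S)-1,2-bis(triethylsilyloxy)ethyl]-3-(4-methoxybenzyloxymethyl)-3-methyloxirane | CC[Si](CC)(CC)OC[C@H](O[Si](CC)(CC)CC)[C@H]1O[C@@]1(C)COCc1ccc(OC)cc1 | intermediate
10 | {(2S,3R)-3-[(1S)-1,2-bis(triethylsilyloxy)ethyl]-2-methyloxiran-2-yl}methanol | CC[Si](CC)(CC)OC[C@H](O[Si](CC)(CC)CC)[C@H]1O[C@@]1(C)CO | intermediate
11 | (2R,3R)-3-[(1S)-1,2-bis(triethylsilyloxy)ethyl]-2-methyloxirane-2-carbaldehyde | CC[Si](CC)(CC)OC[C@H](O[Si](CC)(CC)CC)[C@H]1O[C@@]1(C)C=O | intermediate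
12 | 3-chloroprop-1-ene (allyl chloride) | C=CCCl | starting material
13 | (Z)-(3-chloroprop-2-enyl)diisopinocampheylborane from (+)-B-methoxydiisopinocampheylborane (not isolated) | Cl/C=C\CB([C@H]1C[C@H]2C[C@@H]([C@@H]1C)C2(C)C)[C@H]1C[C@H]2C[C@@H]([C@@H]1C)C2(C)C | intermediate
14 | (1S,2S)-1-{(2S,3R)-3-[(1S)-1,2-bis(triethylsilyloxy)ethyl]-2-methyloxiran-2-yl}-2-chlorobut-3-en-1-ol | CC[Si](CC)(CC)OC[C@H](O[Si](CC)(CC)CC)[C@H]1O[C@@]1(C)[C@H](O)[C@@H](Cl)C=C | intermediate
15 | (2R,3R)-2-[(1S)-1,2-bis(triethylsilyloxy)ethyl]-3-[(2R,3R)-3-ethenyloxiran-2-yl]-3-methyloxirane | CC[Si](CC)(CC)OC[C@H](O[Si](CC)(CC)CC)[C@H]1O[C@@]1(C)[C@@H]1O[C@@H]1C=C | intermediate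
16 | (2S,3R)-3-{(2R,3R)-3-[(1S)-1,2-bis(triethylsilyloxy)ethyl]-2-methyloxiran-2-yl}oxirane-2-carbaldehyde | CC[Si](CC)(CC)OC[C@H](O[Si](CC)(CC)CC)[C@H]1O[C@@]1(C)[C@@H]1O[C@@H]1C=O | intermediate
17 | methyl (triphenylphosphoranylidene)acetate | COC(=O)C=P(c1ccccc1)(c1ccccc1)c1ccccc1 | starting material
18 | methyl iodo(triphenylphosphoranylidene)acetate (not isolated) | COC(=O)C(I)=P(c1ccccc1)(c1ccccc1)c1ccccc1 | intermediate
19 | methyl (2Z)-2-iodoprop-2-enoate carrying at C3 the (2R,3R)-2,3-epoxide, (4R,5R)-4,5-epoxide and (6S)-6,7-bis(triethylsilyloxy) chain | CC[Si](CC)(CC)OC[C@H](O[Si](CC)(CC)CC)[C@H]1O[C@@]1(C)[C@@H]1O[C@@H]1/C=C(\I)C(=O)OC | intermediate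
20 | C14 alcohol of 19, (1Z)-10-iodo (2R,3R,4R,5R,6S) | CC[Si](CC)(CC)OC[C@H](O[Si](CC)(CC)CC)[C@H]1O[C@@]1(C)[C@@H]1O[C@@H]1/C=C(\I)CO | intermediate
21 | open-chain C1–C7 iodide: (1Z)-10-iodo, 14-O-p-methoxybenzyl, 2,3- and 4,5-epoxides, 6,7-bis-O-triethylsilyl (2R,3R,4R,5R,6S) | CC[Si](CC)(CC)OC[C@H](O[Si](CC)(CC)CC)[C@H]1O[C@@]1(C)[C@@H]1O[C@@H]1/C=C(\I)COCc1ccc(OC)cc1 | intermediate
22 | C7 aldehyde of 21, 6-O-triethylsilyl (2R,3R,4R,5R,6R) | O=C[C@H](O[Si](CC)(CC)CC)[C@H]1O[C@@]1(C)[C@@H]1O[C@@H]1/C=C(\I)COCc1ccc(OC)cc1 | intermediate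
23 | ethane-1,2-diol | OCCO | starting material
24 | methyl 2-(dimethoxyphosphoryl)prop-2-enoate | C=C(C(=O)OC)P(=O)(OC)OC | starting material
25 | methyl 2-(dimethoxyphosphoryl)-3-(2-hydroxyethoxy)propanoate | COC(=O)C(COCCO)P(=O)(OC)OC | intermediate
26 | (7E)-enoate with C13H2–O–CH2CH2OH, 6-O-triethylsilyl, diepoxide, (1Z)-10-iodo-14-O-p-methoxybenzyl (2R,3R,4R,5R,6S) | OCCOC/C(C(=O)OC)=C\[C@H](O[Si](CC)(CC)CC)[C@H]1O[C@@]1(C)[C@@H]1O[C@@H]1/C=C(\I)COCc1ccc(OC)cc1 | intermediate
27 | C9 aldehyde of 26 | O=CCOC/C(C(=O)OC)=C\[C@H](O[Si](CC)(CC)CC)[C@H]1O[C@@]1(C)[C@@H]1O[C@@H]1/C=C(\I)COCc1ccc(OC)cc1 | intermediate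
28 | thirteen-membered allylic alcohol, 1(10)Z, 7(11)E (2R,3R,4R,5R,6S; C9 epimers) | OC1COC/C(C(=O)OC)=C\[C@H](O[Si](CC)(CC)CC)[C@H]2O[C@@]2(C)[C@@H]2O[C@@H]2/C=C1/COCc3ccc(OC)cc3 | intermediate
29 | thirteen-membered keto allylic ether, 1(10)Z, 7(11)E (2R,3R,4R,5R,6S) | O=C1COC/C(C(=O)OC)=C\[C@H](O[Si](CC)(CC)CC)[C@H]2O[C@@]2(C)[C@@H]2O[C@@H]2/C=C1/COCc3ccc(OC)cc3 | intermediate
30 | lithium C8=C9 enolate of 29 (not isolated) | [Li]O/C1=C\OC/C(C(=O)OC)=C\[C@H](O[Si](CC)(CC)CC)[C@H]2O[C@@]2(C)[C@@H]2O[C@@H]2/C=C1/COCc3ccc(OC)cc3 | intermediate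
31 | ten-membered C8-hydroxy C9-ketone with C7 α-methylene ester chain (2R,3R,4R,5R,6S,7R,8S) | C=C(C(=O)OC)[C@@H]1[C@H](O)C(=O)/C(COCc3ccc(OC)cc3)=C\[C@H]2O[C@H]2[C@]2(C)O[C@@H]2[C@H]1O[Si](CC)(CC)CC | intermediate
32 | (2Z)-2-methylbut-2-enoic acid (angelic acid) | C/C=C(/C)C(=O)O | starting material
33 | (2Z)-2-methylbut-2-en-1-ol | C/C=C(/C)CO | intermediate
34 | [(2S,3R)-2,3-dimethyloxiran-2-yl]methanol | OC[C@]1(C)O[C@@H]1C | intermediate
35 | (2R,3R)-2,3-dimethyloxirane-2-carboxylic acid | OC(=O)[C@]1(C)O[C@@H]1C | intermediate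
36 | (2R,3R)-2,3-dimethyloxirane-2-carboxylic 2,4,6-trichlorobenzoic anhydride (not isolated) | O=C(OC(=O)[C@]1(C)O[C@@H]1C)c1c(Cl)cc(Cl)cc1Cl | intermediate
37 | C8 (2R,3R)-epoxyangelate of 31 | C=C(C(=O)OC)[C@@H]1[C@H](OC(=O)[C@]2(C)O[C@@H]2C)C(=O)/C(COCc3ccc(OC)cc3)=C\[C@H]2O[C@H]2[C@]2(C)O[C@@H]2[C@H]1O[Si](CC)(CC)CC | intermediate
38 | (9S)-alcohol from 37 | C=C(C(=O)OC)[C@@H]1[C@H](OC(=O)[C@]2(C)O[C@@H]2C)[C@@H](O)/C(COCc3ccc(OC)cc3)=C\[C@H]2O[C@H]2[C@]2(C)O[C@@H]2[C@H]1O[Si](CC)(CC)CC | intermediate
39 | C9 acetate of 38 | C=C(C(=O)OC)[C@@H]1[C@H](OC(=O)[C@]2(C)O[C@@H]2C)[C@@H](OC(C)=O)/C(COCc3ccc(OC)cc3)=C\[C@H]2O[C@H]2[C@]2(C)O[C@@H]2[C@H]1O[Si](CC)(CC)CC | intermediate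
40 | C6 hydroxy methyl ester from 39 (not isolated) | C=C(C(=O)OC)[C@@H]1[C@H](OC(=O)[C@]2(C)O[C@@H]2C)[C@@H](OC(C)=O)/C(COCc3ccc(OC)cc3)=C\[C@H]2O[C@H]2[C@]2(C)O[C@@H]2[C@H]1O | intermediate
41 | 14-O-p-methoxybenzyl 6,12-lactone (target skeleton with C14 as CH2O-PMB) | C=C1C(=O)O[C@H]2[C@H]1[C@H](OC(=O)[C@]1(C)O[C@@H]1C)[C@@H](OC(C)=O)/C(COCc1ccc(OC)cc1)=C\[C@H]1O[C@H]1[C@]1(C)O[C@H]21 | intermediate
42 | C14 allylic alcohol | C=C1C(=O)O[C@H]2[C@H]1[C@H](OC(=O)[C@]1(C)O[C@@H]1C)[C@@H](OC(C)=O)/C(CO)=C\[C@H]1O[C@H]1[C@]1(C)O[C@H]21 | intermediate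
43 | C14 enal | C=C1C(=O)O[C@H]2[C@H]1[C@H](OC(=O)[C@]1(C)O[C@@H]1C)[C@@H](OC(C)=O)/C(C=O)=C\[C@H]1O[C@H]1[C@]1(C)O[C@H]21 | intermediate
44 | target | C=C1C(=O)O[C@H]2[C@H]1[C@H](OC(=O)[C@]1(C)O[C@@H]1C)[C@@H](OC(C)=O)/C(C(=O)O)=C\[C@H]1O[C@H]1[C@]1(C)O[C@H]21 | target

## Step count and risk

Total: 32 steps. Longest linear sequence: 28 steps (steps 1–16, 18–22 and 26–32, from 1 to 44).

**Step 22 (key step).**
- What may go wrong: the cross-conjugated enolate may take another path, namely a [1,2] shift, γ-deprotonation at C2 with opening of the 2,3-epoxide, or attack of the C8 alkoxide on the C12 ester before the quench. The shift may also occur with the wrong face at C8.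
- Fallback: the aza-enolate variant, starting from 29 and returning at 31. Condensation of 29 with 1,1-dimethylhydrazine gives the N,N-dimethylhydrazone of 29 F1. Deprotonation at C8 with LiN(iPr)2 gives an aza-enolate, a softer anion for which the [2,3] shift of α-allyloxy hydrazones is established; it gives the N,N-dimethylhydrazone of 31 F2. Buffered cleavage of the hydrazone (NaIO4, pH 7) then returns 31. A wrong C8 epimer could alternatively be equilibrated through the enol with a mild amine base.

**Step 10.**
- What may go wrong: the Lewis acid needed to release the allylborane may open the trisubstituted epoxide or rearrange the epoxy aldehyde. The reagent's facial preference may also be mismatched with the α-quaternary centre, giving poor selectivity at C2/C3.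
- Fallback: olefination and directed epoxidation, starting from 11 and returning at 16. Still–Gennari olefination of 11 with methyl bis(2,2,2-trifluoroethyl)phosphonoacetate gives the (2Z)-enoate F3. iBu2AlH reduction gives the (Z)-allylic alcohol F4. Katsuki–Sharpless epoxidation with stoichiometric Ti(OiPr)4, D-(−)-diethyl tartrate and t-BuOOH gives the 2,3-epoxy alcohol F5. Dess–Martin oxidation returns 16.

**Step 20.**
- What may go wrong: oligomerization may compete with ring closure. The alkenylchromium species may lose the C14 alkoxide by β-elimination, or be protonated before it reaches the aldehyde.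
- Fallback: the macrocycle is closed at C7=C11 instead, starting from 21 and returning at 28.
  - Phosphonate 25 is oxidized (Dess–Martin) to methyl 2-(dimethoxyphosphoryl)-3-(2-oxoethoxy)propanoate F6.
  - Intermolecular CrCl2/NiCl2 coupling of 21 with F6 gives the open-chain C9 alcohol with C11 phosphonate F7.
  - Acetylation gives the C9 acetate F8, which keeps C9 from becoming a ketone that the phosphonate carbanion would attack in a five-membered olefination.
  - Swern oxidation of the primary silyl ether gives the C7 aldehyde F9.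
  - Horner–Wadsworth–Emmons macrocyclization (LiCl, DBU, MeCN, high dilution) gives the thirteen-membered C9 acetate F10.
  - Methanolysis (K2CO3, MeOH) returns 28.

**Step 27.**
- What may go wrong: hydride may add to the wrong face of the C9 ketone under the control of the ring conformation, or the acrylate may be reduced in a 1,4 sense.
- Fallback: if the major product is the (9R)-alcohol F11, it is not discarded. Starting from 37 by way of F11, a Mitsunobu reaction (PPh3, diisopropyl azodicarboxylate, AcOH) inverts C9 and installs the acetate in one operation, returning at 39.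

**Step 29.**
- What may go wrong: the freed O6 may take up the C8 acyl group instead of closing the lactone. The epoxide may migrate to C5–C6, or the hydroxy ester may fail to close.
- Fallback: the lactone is closed earlier, while C9 is still sp2 and the ring is shaped differently, starting from 37 and returning at 41. HF·pyridine treatment of 37 gives the C9-keto 6,12-lactone F12. Luche reduction gives the (9S)-hydroxy lactone F13. Acetylation returns 41.

## Further compounds

F1 | step 22 | N,N-dimethylhydrazone of 29 | CN(C)N=C1COC/C(C(=O)OC)=C\[C@H](O[Si](CC)(CC)CC)[C@H]2O[C@@]2(C)[C@@H]2O[C@@H]2/C=C1/COCc3ccc(OC)cc3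
F2 | step 22 | N,N-dimethylhydrazone of 31 | C=C(C(=O)OC)[C@@H]1[C@H](O)C(=NN(C)C)/C(COCc3ccc(OC)cc3)=C\[C@H]2O[C@H]2[C@]2(C)O[C@@H]2[C@H]1O[Si](CC)(CC)CC
F3 | step 10 | methyl (2Z)-3-{(2S,3R)-3-[(1S)-1,2-bis(triethylsilyloxy)ethyl]-2-methyloxiran-2-yl}prop-2-enoate | CC[Si](CC)(CC)OC[C@H](O[Si](CC)(CC)CC)[C@H]1O[C@@]1(C)/C=C\C(=O)OC
F4 | step 10 | (2Z)-3-{(2S,3R)-3-[(1S)-1,2-bis(triethylsilyloxy)ethyl]-2-methyloxiran-2-yl}prop-2-en-1-ol | CC[Si](CC)(CC)OC[C@H](O[Si](CC)(CC)CC)[C@H]1O[C@@]1(C)/C=C\CO
F5 | step 10 | {(2R,3R)-3-[(2R,3R)-3-[(1S)-1,2-bis(triethylsilyloxy)ethyl]-2-methyloxiran-2-yl]oxiran-2-yl}methanol | CC[Si](CC)(CC)OC[C@H](O[Si](CC)(CC)CC)[C@H]1O[C@@]1(C)[C@@H]1O[C@@H]1CO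
F6 | step 20 | methyl 2-(dimethoxyphosphoryl)-3-(2-oxoethoxy)propanoate | COC(=O)C(COCC=O)P(=O)(OC)OC
F7 | step 20 | open-chain C9 alcohol with C11 phosphonate, 6,7-bis-O-triethylsilyl, 14-O-p-methoxybenzyl | CC[Si](CC)(CC)OC[C@H](O[Si](CC)(CC)CC)[C@H]1O[C@@]1(C)[C@@H]1O[C@@H]1/C=C(/COCc1ccc(OC)cc1)C(O)COCC(C(=O)OC)P(=O)(OC)OC
F8 | step 20 | C9 acetate of F7 | CC[Si](CC)(CC)OC[C@H](O[Si](CC)(CC)CC)[C@H]1O[C@@]1(C)[C@@H]1O[C@@H]1/C=C(/COCc1ccc(OC)cc1)C(OC(C)=O)COCC(C(=O)OC)P(=O)(OC)OC
F9 | step 20 | C7 aldehyde of F8 | O=C[C@H](O[Si](CC)(CC)CC)[C@H]1O[C@@]1(C)[C@@H]1O[C@@H]1/C=C(/COCc1ccc(OC)cc1)C(OC(C)=O)COCC(C(=O)OC)P(=O)(OC)OC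
F10 | step 20 | thirteen-membered C9 acetate (acetate of 28) | CC(=O)OC1COC/C(C(=O)OC)=C\[C@H](O[Si](CC)(CC)CC)[C@H]2O[C@@]2(C)[C@@H]2O[C@@H]2/C=C1/COCc3ccc(OC)cc3
F11 | step 27 | (9R)-alcohol, C9 epimer of 38 | C=C(C(=O)OC)[C@@H]1[C@H](OC(=O)[C@]2(C)O[C@@H]2C)[C@H](O)/C(COCc3ccc(OC)cc3)=C\[C@H]2O[C@H]2[C@]2(C)O[C@@H]2[C@H]1O[Si](CC)(CC)CC
F12 | step 29 | C9-keto 6,12-lactone with C8 epoxyangelate and 14-O-p-methoxybenzyl | C=C1C(=O)O[C@H]2[C@H]1[C@H](OC(=O)[C@]1(C)O[C@@H]1C)C(=O)/C(COCc1ccc(OC)cc1)=C\[C@H]1O[C@H]1[C@]1(C)O[C@H]21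
F13 | step 29 | (9S)-hydroxy 6,12-lactone with C8 epoxyangelate and 14-O-p-methoxybenzyl | C=C1C(=O)O[C@H]2[C@H]1[C@H](OC(=O)[C@]1(C)O[C@@H]1C)[C@@H](O)/C(COCc1ccc(OC)cc1)=C\[C@H]1O[C@H]1[C@]1(C)O[C@H]21
A1 | alternative 1 | ten-membered C8 ketone with C2≡C3 alkyne, cis C1=C10 2-(trimethylsilyl)ethyl ester, 4,5-epoxide, 6,7-trans lactone and 9-O-tert-butyldimethylsilyl | O=C1[C@H]2CC(=O)O[C@@H]2[C@H]3O[C@@]3(C)C#C/C=C(/C(=O)OCC[Si](C)(C)C)[C@@H]1O[Si](C)(C)C(C)(C)C
A2 | alternative 2 | 9-O-desacetyl derivative of the target as its 2-(trimethylsilyl)ethyl ester | C=C1C(=O)O[C@H]2[C@H]1[C@H](OC(=O)[C@]1(C)O[C@@H]1C)[C@@H](O)/C(C(=O)OCC[Si](C)(C)C)=C\[C@H]1O[C@H]1[C@]1(C)O[C@H]21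
A3 | alternative 3 | ten-membered C6 ketone with both epoxides, cis C1=C10 2-(trimethylsilyl)ethyl ester, 8-O-p-methoxybenzyl and 9-O-tert-butyldimethylsilyl | O=C2C[C@H](OCc3ccc(OC)cc3)[C@@H](O[Si](C)(C)C(C)(C)C)/C(C(=O)OCC[Si](C)(C)C)=C\[C@H]1O[C@H]1[C@]1(C)O[C@H]21
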